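**Plan**
- Retrosynthesis first cuts the O–CH3 bond of a methyl-protected phenol and returns ring B to its dihydro level, a 2-bromocyclohexadienyl aryl ether.
- The enabling feature is in ring B: the brominated carbon C2' is a single carbon between the ether-bearing C1' and C3'. Cutting C1'–C2' and C2'–C3' removes it as dibromocarbene and leaves a cyclopent-1-enyl aryl ether, whose enol ether double bond is where a CBr unit can be inserted.
- Further cuts are the O–C1' bond (copper-mediated O-alkenylation of a phenol) and the three C–Br bonds of ring A (one Sandmeyer, two amine-directed brominations), back to 5-amino-2-methoxyphenol.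
- Forward: ring A is bought and brominated, the five-membered ring is attached through oxygen and grows into six-membered ring B by one-carbon expansion, then dehydrogenation and demethylation finish.
- Stereochemistry: the target has no stereocentre and no stereogenic double bond; the centres of the two transient intermediates of the ring expansion are racemic and are erased.

Key step: step 4

**Step 1**
Reactants: 1 5-amino-2-methoxyphenol
Product: 2 3-amino-2,4-dibromo-6-methoxyphenol
Conditions: NBS (2.05 equiv), MeCN, −10 → 0 °C
Reagents that add atoms: N-bromosuccinimide, O=C1CCC(=O)N1Br
Why: Electrophilic aromatic bromination: the two carbons flanking the amino group are also ortho and para to the hydroxyl, so both directors reinforce each other there, whereas the remaining C–H is activated by the methoxy group alone, and two equivalents of NBS in the cold should stop at the dibromide without oxidising the aminophenol.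

**Step 2**
Reactants: 2 3-amino-2,4-dibromo-6-methoxyphenol
Product: 4 2,3,4-tribromo-6-methoxyphenol, via diazonium hydrogensulfate 3 (not isolated)
Conditions: NaNO2, H2SO4, AcOH, 0–10 °C; then CuBr (0.3 equiv), 48% aq HBr, 60 °C
Reagents that add atoms: hydrogen bromide, Br
Why: Sandmeyer reaction: the weakly basic, doubly ortho-brominated aniline is diazotised in nitrosylsulfuric acid medium, CuBr reduces the diazonium ion to the aryl radical, which takes bromine from the divalent copper bromide so formed, and azo coupling cannot compete because every position ortho and para to the free hydroxyl is blocked.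

**Step 3**
Reactants: 4 2,3,4-tribromo-6-methoxyphenol; 5 cyclopent-1-en-1-ylboronic acid (2.5 equiv)
Product: 6 1,2,3-tribromo-4-(cyclopent-1-en-1-yloxy)-5-methoxybenzene
Conditions: Cu(OAc)2 (2 equiv), pyridine, Et3N, 4 Å MS, CH2Cl2, air, rt; chromatography on Et3N-deactivated silica
Reagents that add atoms: none
Why: Chan–Lam coupling: phenoxide and the alkenyl group of 5 meet on copper and reductive elimination from a trivalent copper intermediate forms the O–C(sp2) bond at room temperature with a weak amine base, conditions that leave the three aryl bromides untouched, while the excess of 5 offsets protodeboronation.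

**Step 4**
Reactants: 6 1,2,3-tribromo-4-(cyclopent-1-en-1-yloxy)-5-methoxybenzene; 7 bromoform (2 equiv)
Product: 10 1,2,3-tribromo-4-[(6-bromocyclohexa-1,5-dien-1-yl)oxy]-5-methoxybenzene, via dibromocyclopropane 8 (not isolated), via allylic bromide 9 (not isolated)
Conditions: KOtBu (2.5 equiv), pentane–PhMe, −20 → 0 °C; cold filtration and solvent swap; then 2,6-lutidine (3 equiv), PhMe, 80 °C
Reagents that add atoms: none
Why: KOtBu deprotonates 7 and the tribromomethyl anion loses bromide, so that singlet dibromocarbene adds in a concerted [2+1] cycloaddition to the enol ether double bond of 6, the most electron-rich π bond present, closing the three-membered ring of 8 and forming the C1'–C2' and C2'–C3' bonds. On warming, 8 opens by the disrotatory two-electron electrocyclic cyclopropyl-to-allyl process, the endo bromide leaving with a push from the ether oxygen while the shared C–C bond breaks, so six-membered ring B arises by one-carbon expansion of the five-membered ring and not by an end-to-end cyclisation. Ion-pair return should give allylic bromide 9, which ionises again to the oxygen-stabilised 2-bromoallyl cation and gives up a proton of the methylene next to the cationic carbon to 2,6-lutidine, leading to diene 10. The closest known reaction type is the dihalocarbene ring expansion of cyclic alkyl and silyl enol ethers to 2-halo-3-alkoxycycloalka-1,3-dienes and 2-halocycloalkenones, a carbocyclic relative of the Ciamician–Dennstedt rearrangement. No stereocentre is left in 10, since those of 8 and 9 are racemic and are destroyed, and a diene isomer with the second double bond on the other side of the bromine-bearing carbon would give the same arene in step 5. Two chemoselectivities are needed: the carbene has a single alkene to attack because ring A carries only one, deactivated C–H, and the cation must lose a proton instead of being trapped, which removal of tBuOH before warming, dry conditions and a hindered base should secure.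

**Step 5**
Reactants: 10 1,2,3-tribromo-4-[(6-bromocyclohexa-1,5-dien-1-yl)oxy]-5-methoxybenzene
Product: 11 1,2,3-tribromo-4-(2-bromophenoxy)-5-methoxybenzene
Conditions: DDQ (1.2 equiv), PhMe, rt → 60 °C
Reagents that add atoms: none
Why: Dehydrogenative aromatisation with a high-potential quinone: DDQ abstracts hydride from an allylic CH2 of the diene and the cation loses a proton, driven by the gain of aromaticity, while the electron-poor ring A, the aryl bromides and the vinylic bromine are inert to DDQ.

**Step 6**
Reactants: 11 1,2,3-tribromo-4-(2-bromophenoxy)-5-methoxybenzene
Product: 12 3,4,5-tribromo-2-(2-bromophenoxy)phenol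
Conditions: BBr3 (3 equiv), CH2Cl2, −78 °C → rt; then H2O
Reagents that add atoms: none
Why: Lewis-acid cleavage of an aryl methyl ether: BBr3 binds the methoxy oxygen and bromide attacks the methyl carbon in an SN2 reaction, whereas the diaryl ether offers no sp3 carbon and the aryl bromides are unaffected, so hydrolysis of the aryl borate on work-up should give 12.

**Compound list**
1 | 5-amino-2-methoxyphenol | COc1ccc(N)cc1O | starting material
2 | 3-amino-2,4-dibromo-6-methoxyphenol | COc1cc(Br)c(N)c(Br)c1O | intermediate
3 | 2,6-dibromo-3-hydroxy-4-methoxybenzenediazonium hydrogensulfate | COc1cc(Br)c([N+]#N)c(Br)c1O.OS(=O)(=O)[O-] | intermediate (not isolated)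
4 | 2,3,4-tribromo-6-methoxyphenol | COc1cc(Br)c(Br)c(Br)c1O | intermediate
5 | cyclopent-1-en-1-ylboronic acid | OB(O)C1=CCCC1 | starting material
6 | 1,2,3-tribromo-4-(cyclopent-1-en-1-yloxy)-5-methoxybenzene | COc1cc(Br)c(Br)c(Br)c1OC1=CCCC1 | intermediate
7 | bromoform | BrC(Br)Br | starting material
8 | 1,2,3-tribromo-4-[(6,6-dibromobicyclo[3.1.0]hexan-1-yl)oxy]-5-methoxybenzene (racemic; the cis ring fusion is the only possible one) | COc1cc(Br)c(Br)c(Br)c1OC12CCCC1C2(Br)Br | intermediate (not isolated)
9 | 1,2,3-tribromo-4-[(2,3-dibromocyclohex-1-en-1-yl)oxy]-5-methoxybenzene (racemic) | COc1cc(Br)c(Br)c(Br)c1OC1=C(Br)C(Br)CCC1 | intermediate (not isolated)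
10 | 1,2,3-tribromo-4-[(6-bromocyclohexa-1,5-dien-1-yl)oxy]-5-methoxybenzene | COc1cc(Br)c(Br)c(Br)c1OC1=CCCC=C1Br | intermediate
11 | 1,2,3-tribromo-4-(2-bromophenoxy)-5-methoxybenzene | COc1cc(Br)c(Br)c(Br)c1Oc1ccccc1Br | intermediate
12 | 3,4,5-tribromo-2-(2-bromophenoxy)phenol | Oc1cc(Br)c(Br)c(Br)c1Oc1ccccc1Br | target

**Step count**
Total: 6 steps. Longest linear sequence: 6 steps (1 → 12).

**Steps most likely to fail**

Step 4 (key step). The ring-opened cation may be captured by tert-butanol, tert-butoxide or traces of water, which cleaves the C1'–O bond and returns the phenol. Cyclopropanation may also be slow, because the enol ether shares its oxygen lone pair with a hindered, electron-poor arene, and a second carbene may add once the diene has formed. The fallback gives up the ring expansion and sets out from 4. 1-Bromo-2-iodobenzene is oxidised with mCPBA and TsOH·H2O in MeCN and condensed in the same pot with 1,3,5-trimethoxybenzene to (2-bromophenyl)(2,4,6-trimethoxyphenyl)iodonium 4-methylbenzenesulfonate F1. The phenoxide of 4 (K2CO3, MeCN, 55 °C) should attack iodine, and ligand coupling should transfer the 2-bromophenyl group, the electron-rich trimethoxyphenyl group staying on iodine. This metal-free O-arylation leaves the aryl bromides alone and comes back to the route at 11, replacing steps 3 to 5.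

Step 3. Transmetalation and C–O bond formation may be slow at a phenol that is substituted at both ortho positions and electron-poor, while protodeboronation and oxidative homocoupling use up 5. The acid-labile enol ether may also hydrolyse during purification. The fallback sets out from 4 and reaches the same ether by double-bond migration. A Mitsunobu reaction with cyclopent-2-en-1-ol (PPh3, DIAD, THF, 0 °C → rt) should give 1,2,3-tribromo-4-(cyclopent-2-en-1-yloxy)-5-methoxybenzene F2; direct and allylic substitution give the same constitution here. A ruthenium hydride catalyst (RuHCl(CO)(PPh3)3, PhMe, 80 °C) should then move the double bond into conjugation with oxygen, coming back at 6.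

Step 2. Diazotisation of a weakly basic aniline flanked by two bromines may stay incomplete, and hydrodediazoniation or hydrolysis of the diazonium ion may compete with bromine transfer. The fallback reverses the order of events and sets out from 1. The unhindered aniline is diazotised (NaNO2, H2SO4, 0 °C) to 3-hydroxy-4-methoxybenzenediazonium hydrogensulfate F3, which is not isolated, and CuBr in aqueous HBr should give 5-bromo-2-methoxyphenol F4. Two equivalents of NBS in MeCN at 0 °C should then brominate para and ortho to the hydroxyl, which is now the only strong director, and come back at 4, replacing steps 1 and 2.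

**Further compounds**
F1 | step 4 | (2-bromophenyl)(2,4,6-trimethoxyphenyl)iodonium 4-methylbenzenesulfonate | COc1cc(OC)c([I+]c2ccccc2Br)c(OC)c1.Cc1ccc(cc1)S(=O)(=O)[O-]
F2 | step 3 | 1,2,3-tribromo-4-(cyclopent-2-en-1-yloxy)-5-methoxybenzene (racemic) | COc1cc(Br)c(Br)c(Br)c1OC1C=CCC1
F3 | step 2 | 3-hydroxy-4-methoxybenzenediazonium hydrogensulfate | COc1ccc([N+]#N)cc1O.OS(=O)(=O)[O-]
F4 | step 2 | 5-bromo-2-methoxyphenol | COc1ccc(Br)cc1O
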